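The constants are those of an exercise; the flask was simulated.

The ratio I watch is the split: the rate at which partner B goes into second intermediate over the rate at which it goes into open intermediate. I work it first for grey, where the feed sets the second rate, so the split is 5.94 at the start.

common to all: partner B 12.0 mM; time 6.0 min
- green: starting material 10 mM (in portions, 3, over 5.0 min); partner A 15.0 mM; temperature 35 °C; first portion at the start, last at 5.0 min
- violet: starting material 10 mM (fed, over 5.0 min); partner A 15.0 mM; the addition at −5 °C, then warmed to 35 °C; the feed brings no volume worth counting
- red: starting material 10 mM; partner A 15.0 mM; everything together at the start at −5 °C, warmed to 35 °C at 5.0 min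
- grey: starting material 10 mM (fed, over 5.0 min); partner A 15.0 mM; temperature 35 °C; all else is in the flask from the start; the feed brings no volume worth counting
- ochre: starting material 10 mM; partner A 15.0 mM; temperature 35 °C; everything together at the start
- teal: starting material 10 mM; partner A 15.0 mM (fed, over 80 s); temperature 35 °C; all else is in the flask from the start; the feed brings no volume worth counting

1. the flask with the highest amount of homo product, in percent of the starting material charged ("all alike" if they lie within 1.5 percentage points) (green / violet / red / grey / ochre / teal / all alike)
2. final homo product, as a percentage of the starting material charged, in green
3. final homo product, as a percentage of the starting material charged, in violet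
4. final homo product, as a percentage of the starting material charged, in red
5. final homo product, as a percentage of the starting material charged, in grey
6. final homo product, as a percentage of the starting material charged, in ochre
7. final homo product, as a percentage of the starting material charged, in teal

- in percentages every species weighs as the starting material in it: one homo product counts as two
- a step written with two of one species runs at k times the square of its concentration and takes two of it each time
- the constants hold at 35 °C; other temperatures follow from the activation energies and enthalpies

    2 open intermediate → homo product (k1 = 47 L mol⁻¹ s⁻¹, Ea1 = 54.0 kJ mol⁻¹)
    partner B + partner A → second intermediate (k2 = 1.1 L mol⁻¹ s⁻¹, Ea2 = 45.0 kJ mol⁻¹)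
    starting material ⇌ dormant form (K3 = 1.9, k3 = 0.32 s⁻¹, Ea3 = 87.0 kJ mol⁻¹, ΔH3 = −16.0 kJ mol⁻¹)
    open intermediate + second intermediate → target (k4 = 110 L mol⁻¹ s⁻¹, Ea4 = 50.0 kJ mol⁻¹)
    starting material + partner B → open intermediate (k5 = 20 L mol⁻¹ s⁻¹, Ea5 = 49.0 kJ mol⁻¹)
    starting material → decomposition product (k6 = 9.3 × 10⁻⁶ s⁻¹, Ea6 = 94.0 kJ mol⁻¹)
    (constants at 35 °C)

Partner B is the limiting reagent of the two routes that share it, since 12.0 mM stands against 25.0 mM of starting material and partner A together. Each target takes one open and one second intermediate, so I reckon the homo product as open intermediate made minus second intermediate made, where that difference is positive.

I build grey up. With opening and pairing by themselves, starting material has a half-life of 2.89 s against a feed of 5.0 min, so it opens as it arrives. Partner B covers the charge, so I reckon the homo product at 100%.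

Now I add partner A. The split of 5.94 is above one, so second intermediate runs ahead. But the split drifts down with partner B, whose half-life by this step is 0.700 min. Over 3 such half-lives the feed brings 4.20 mM, which I take as the open intermediate made. That leaves 7.80 mM for second intermediate, so the difference is negative and I reckon grey's homo product near zero.

Last comes the dormant form. It exchanges with a relaxation half-life of 1.42 s, and at partner B as charged it stretches the opening half-life to 8.38 s, still short against the feed. So in grey I leave my reckoning as it stands.

In ochre the same ratio is set by the pool of starting material. At the charged amounts it is 0.0825 without the dormant form and 0.239 once the dormant form has balanced with the starting material. It climbs as the pool falls. If 0.7 of partner B opens, the split has reached 1.14 by then; I take that share as my estimate, and it gives 48.0% homo product. Teal begins with no partner A in the flask, so its split begins at nothing, lower than ochre's, and I put it above ochre. I reckon no figures for green, violet and red.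

The forecast names teal as highest, and gives green 7%, violet 42%, red 48%, grey 2.5%, ochre 50% and teal 64%. Its ground for green and grey is that slow or portioned addition lets “the second intermediate stay ahead”. My grey lies lower than its figure and my ochre just below its figure.

The simulation gives teal as highest, with green 9.49%, violet 38.5%, red 58.9%, grey 0.339%, ochre 51.9% and teal 76.0%. The forecast stands 11 percentage points low on red and 12 points low on teal, and within its tolerance elsewhere.

Grey's neighbour, charged with 6.0 mM of partner A, has a starting split of 2.38, still above one. Yet 22% of that partner A remains at the end, so second intermediate made comes to 4.67 mM. With 0.994% of partner B left in this neighbour, I count 7.21 mM opened. The difference is 25.4% of the charge, and this neighbour holds 1.96% open intermediate and 23.6% homo product.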